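**Plan**

- Numbering used here: oxolane O1, C2 (ring A, 3,4-dimethoxyphenyl), C3 and C4 (cis methyls), C5 (ring B, 4-hydroxy-3,5-dimethoxyphenyl); the target is (2S,3S,4R,5R) in this numbering.
- Retrosynthetic cuts, in order: C5–ring B (Friedel–Crafts on an oxocarbenium ion), then removal of O1 from the O1–C2 bond (retro-Baeyer–Villiger), then C2–C3 and C4–C5 ([2+2]).
- Enabling feature: the chain C2(ring A)–C3(Me)–C4(Me)–C5 is a 2-aryl-3,4-dimethylcyclobutanone with C5 as the carbonyl carbon, and O1 belongs in its C2–C5 bond.
- Forward order: arylacetamide, then keteniminium ion plus cis-2-butene to close the cyclobutane, oxygen insertion to expand it to the oxolane (as lactone), lactol acetate, ring B attached last.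
- Stereochemistry: C3/C4 cis from the Z-alkene, their absolute sense from a trans-2,5-dimethylpyrrolidine auxiliary; C2 by equilibration trans to the C3 methyl and kept by retentive migration; C5 by arylation anti to the C4 methyl.

Key step: step 2

The antipode of auxiliary 2 that delivers the (3S,4R) sense at the butene-derived carbons is used in step 1.

**Step 1**
Reactants: 1 homoveratric acid, 2-(3,4-dimethoxyphenyl)acetic acid; 2 trans-2,5-dimethylpyrrolidine (one antipode)
Product: 4 amide 2-(3,4-dimethoxyphenyl)-1-(trans-2,5-dimethylpyrrolidin-1-yl)ethan-1-one, via acid chloride 3 (not isolated)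
Conditions: (COCl)2, DMF (cat.), CH2Cl2, 0 °C to rt, evaporate; then 2, Et3N, CH2Cl2, 0 °C to rt
Reagents that add atoms: none
Why: Acylation of the hindered secondary amine by an acid chloride (made with oxalyl chloride and catalytic DMF) is a standard Schotten–Baumann-type amide formation that creates no stereocentre and leaves those of 2 untouched.

**Step 2**
Reactants: 4 amide 2-(3,4-dimethoxyphenyl)-1-(trans-2,5-dimethylpyrrolidin-1-yl)ethan-1-one; 5 cis-2-butene
Product: 9 cyclobutanone (2S,3S,4R)-2-(3,4-dimethoxyphenyl)-3,4-dimethylcyclobutan-1-one, via keteniminium triflate 6 (not isolated), via cyclobutaniminium triflate 7 (not isolated), via crude C2-epimeric ketone 8 (not isolated)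
Conditions: Tf2O, 2,6-di-tert-butylpyridine, 5 (excess, condensed in), CH2Cl2, sealed tube, −30 °C to rt; then H2O, rt; aqueous wash; then DBU (cat.), CH2Cl2, 0 °C
Reagents that add atoms: water, O
Why: Tf2O triflates the amide oxygen and 2,6-di-tert-butylpyridine removes the benzylic proton, so that loss of triflate gives the linear keteniminium ion 6, whose electrophilic central carbon (the future C5, target numbering) is attacked by cis-2-butene in an asynchronous [2+2] cycloaddition in which C5–C4 forms ahead of C2–C3; this is the known keteniminium–alkene cyclobutanone synthesis, including its auxiliary-controlled form with amides of twofold-symmetric pyrrolidines. The cyclobutane ring is closed by this intermolecular [2+2] addition, the second bond forming when the enamine-like carbon C2 collapses on the developing cation at C3 faster than the C3–C4 bond can rotate. C3 and C4 take their cis relationship from the Z geometry of 5, because the addition is suprafacial on the alkene, and their absolute sense from the pyrrolidinium unit, whose two methyl groups flank the approach to C5 unequally. Water then hydrolyses iminium salt 7 and releases the auxiliary, and C2, which is formed as a mixture, is set by thermodynamic control: its proton is benzylic and α to the carbonyl, so a trace of DBU should converge the epimers 8 on the isomer 9 with ring A trans to the C3 methyl. The step therefore needs face selectivity at the butene-derived carbons (from the auxiliary), retention of alkene geometry (from the near-concerted bond formation) and equilibration at C2 without touching C4 (from the large acidity gap between the aryl-bearing and the methyl-bearing α-carbon).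

**Step 3**
Reactants: 9 cyclobutanone (2S,3S,4R)-2-(3,4-dimethoxyphenyl)-3,4-dimethylcyclobutan-1-one
Product: 10 lactone (3R,4S,5S)-5-(3,4-dimethoxyphenyl)-3,4-dimethyloxolan-2-one
Conditions: mCPBA, CH2Cl2, 0 °C to rt
Reagents that add atoms: mCPBA (3-chloroperoxybenzoic acid), O=C(OO)c1cccc(Cl)c1
Why: Baeyer–Villiger oxidation of a cyclobutanone is driven by strain release, and the secondary benzylic carbon C2, made electron-rich by ring A, should migrate in preference to the methyl-bearing C4 and with retention, so O1 enters the C2–C5 bond and no stereocentre changes.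

**Step 4**
Reactants: 10 lactone (3R,4S,5S)-5-(3,4-dimethoxyphenyl)-3,4-dimethyloxolan-2-one
Product: 11 lactol (3R,4S,5S)-5-(3,4-dimethoxyphenyl)-3,4-dimethyloxolan-2-ol (anomeric mixture)
Conditions: i-Bu2AlH (1.1 equiv), CH2Cl2, −78 °C
Reagents that add atoms: none
Why: Partial reduction of the γ-lactone with i-Bu2AlH at −78 °C stops at the tetrahedral aluminium hemiacetal and gives the lactol on work-up; the new anomeric centre is a mixture that does not matter because it is flattened in step 6.

**Step 5**
Reactants: 11 lactol (3R,4S,5S)-5-(3,4-dimethoxyphenyl)-3,4-dimethyloxolan-2-ol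
Product: 12 acetate (3R,4S,5S)-5-(3,4-dimethoxyphenyl)-3,4-dimethyloxolan-2-yl acetate (anomeric mixture)
Conditions: Ac2O, pyridine, DMAP (cat.), CH2Cl2, 0 °C to rt
Reagents that add atoms: acetic anhydride, CC(=O)OC(C)=O
Why: DMAP-catalysed O-acylation of the hemiacetal hydroxyl turns it into a good leaving group for oxocarbenium formation; the ring stereocentres are not involved.

**Step 6**
Reactants: 12 acetate (3R,4S,5S)-5-(3,4-dimethoxyphenyl)-3,4-dimethyloxolan-2-yl acetate; 13 2,6-dimethoxyphenol
Product: 14 target 4-[(2R,3R,4S,5S)-5-(3,4-dimethoxyphenyl)-3,4-dimethyloxolan-2-yl]-2,6-dimethoxyphenol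
Conditions: 13 (excess), BF3·OEt2, CH2Cl2, −78 to −20 °C
Reagents that add atoms: none
Why: BF3·OEt2 ionises the anomeric acetate to a cyclic oxocarbenium ion that alkylates 13 in a Friedel–Crafts reaction at the carbon para to the free hydroxyl (the only strongly activated, unhindered position); the arene should approach C5 from the face opposite the two cis methyl groups, which places ring B trans to the C4 methyl and cis to ring A, the arrangement that is also the more stable one should the benzylic ether re-ionise.

**Compound list**

1 | 2-(3,4-dimethoxyphenyl)acetic acid (homoveratric acid) | COc1ccc(CC(=O)O)cc1OC | starting material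
2 | trans-2,5-dimethylpyrrolidine (one antipode; auxiliary stereocentres left unspecified in the SMILES of 2, 4, 6 and 7) | CC1CCC(C)N1 | starting material
3 | 2-(3,4-dimethoxyphenyl)acetyl chloride | COc1ccc(CC(=O)Cl)cc1OC | intermediate
4 | 2-(3,4-dimethoxyphenyl)-1-(trans-2,5-dimethylpyrrolidin-1-yl)ethan-1-one | COc1ccc(CC(=O)N2C(C)CCC2C)cc1OC | intermediate
5 | cis-2-butene | C/C=C\C | starting material
6 | 1-[2-(3,4-dimethoxyphenyl)ethenylidene]-trans-2,5-dimethylpyrrolidin-1-ium trifluoromethanesulfonate | COc1ccc(C=C=[N+]2C(C)CCC2C)cc1OC.[O-]S(=O)(=O)C(F)(F)F | intermediate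
7 | 1-[(3S,4R)-2-(3,4-dimethoxyphenyl)-3,4-dimethylcyclobutylidene]-trans-2,5-dimethylpyrrolidin-1-ium trifluoromethanesulfonate, C2 epimers | COc1ccc(C2C(=[N+]3C(C)CCC3C)[C@H](C)[C@@H]2C)cc1OC.[O-]S(=O)(=O)C(F)(F)F | intermediate
8 | (3S,4R)-2-(3,4-dimethoxyphenyl)-3,4-dimethylcyclobutan-1-one, mixture of C2 epimers | COc1ccc(C2C(=O)[C@H](C)[C@@H]2C)cc1OC | intermediate
9 | (2S,3S,4R)-2-(3,4-dimethoxyphenyl)-3,4-dimethylcyclobutan-1-one | COc1ccc([C@H]2C(=O)[C@H](C)[C@@H]2C)cc1OC | intermediate
10 | (3R,4S,5S)-5-(3,4-dimethoxyphenyl)-3,4-dimethyloxolan-2-one | COc1ccc([C@H]2OC(=O)[C@H](C)[C@@H]2C)cc1OC | intermediate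
11 | (3R,4S,5S)-5-(3,4-dimethoxyphenyl)-3,4-dimethyloxolan-2-ol, anomeric mixture | COc1ccc([C@H]2OC(O)[C@H](C)[C@@H]2C)cc1OC | intermediate
12 | (3R,4S,5S)-5-(3,4-dimethoxyphenyl)-3,4-dimethyloxolan-2-yl acetate, anomeric mixture | COc1ccc([C@H]2OC(OC(C)=O)[C@H](C)[C@@H]2C)cc1OC | intermediate
13 | 2,6-dimethoxyphenol | COc1cccc(OC)c1O | starting material
14 | 4-[(2R,3R,4S,5S)-5-(3,4-dimethoxyphenyl)-3,4-dimethyloxolan-2-yl]-2,6-dimethoxyphenol (IUPAC numbering starts at the phenol-bearing carbon) | COc1ccc([C@H]2O[C@@H](c3cc(OC)c(O)c(OC)c3)[C@H](C)[C@@H]2C)cc1OC | target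

**Step count and risks**

Total steps: 6. Longest linear sequence: 6 steps (1 to 14).

Steps most likely to fail:

1. Step 2. The auxiliary may discriminate poorly between the two senses of addition at the butene-derived carbons. Because C2 is equilibrated afterwards, any such leakage appears directly as the enantiomer of 9. A long-lived cation could also erode the cis-methyl relationship. Fallback: enantiomeric purity is secured by resolution instead of by the cycloaddition alone. Lactone 10, of whatever enantiomeric purity, is opened with (S)-1-phenylethylamine and AlMe3 (toluene, 60 °C) to the γ-hydroxy amide (2R,3S,4S)-4-(3,4-dimethoxyphenyl)-4-hydroxy-2,3-dimethyl-N-[(1S)-1-phenylethyl]butanamide F1. F1 is freed from its diastereomers by crystallisation or chromatography and relactonised with TsOH in warm toluene. The fallback sets out from 10 and returns to 10, now as a single stereoisomer.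

2. Step 6. The phenol may react through oxygen or through the ring carbon next to a methoxy group, the arene may approach the oxocarbenium carbon from the wrong face, or the cation may lose the C4 proton and scramble that centre. Fallback: the carbon–carbon bond site is fixed beforehand with an organometallic nucleophile. Lactol 11 is converted with benzenesulfinic acid and CaCl2 in CH2Cl2 into the anomeric sulfone (3R,4S,5S)-2-(benzenesulfonyl)-5-(3,4-dimethoxyphenyl)-3,4-dimethyloxolane F2. The Grignard reagent [4-(benzyloxy)-3,5-dimethoxyphenyl]magnesium bromide F3, made from purchasable 2-(benzyloxy)-5-bromo-1,3-dimethoxybenzene and Mg in THF, then displaces the sulfinate in the presence of ZnBr2 (THF, rt). This should give the benzyl ether (2R,3R,4S,5S)-2-[4-(benzyloxy)-3,5-dimethoxyphenyl]-5-(3,4-dimethoxyphenyl)-3,4-dimethyloxolane F4, with the aryl group again entering anti to the neighbouring methyl. Hydrogenolysis (H2, Pd/C, EtOAc) frees the phenol. The fallback sets out from 11 and rejoins the route at 14.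

3. Step 3. Migration of the methyl-bearing carbon C4 may compete with that of the benzylic carbon, or the peracid may attack the electron-rich ring A. Fallback: the oxygen is inserted photochemically, without a peracid. Irradiation of ketone 9 in methanol through Pyrex (wavelengths above 300 nm) should cause Norrish α-cleavage on the benzylic side. The acyl/benzyl biradical recloses on oxygen to an oxacarbene, which inserts into the O–H bond of methanol. The product of this known cyclobutanone ring expansion is the methyl acetal (3R,4S,5S)-5-(3,4-dimethoxyphenyl)-2-methoxy-3,4-dimethyloxolane F5, already at the oxidation level of 12. F5 is taken into step 6 in place of 12 (13, BF3·OEt2, CH2Cl2). The fallback sets out from 9 and rejoins the route at 14.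

**Further compounds**

F1 | step 2 | (2R,3S,4S)-4-(3,4-dimethoxyphenyl)-4-hydroxy-2,3-dimethyl-N-[(1S)-1-phenylethyl]butanamide | COc1ccc([C@@H](O)[C@@H](C)[C@@H](C)C(=O)N[C@@H](C)c2ccccc2)cc1OC
F2 | step 6 | (3R,4S,5S)-2-(benzenesulfonyl)-5-(3,4-dimethoxyphenyl)-3,4-dimethyloxolane, C2 epimers | COc1ccc([C@H]2OC(S(=O)(=O)c3ccccc3)[C@H](C)[C@@H]2C)cc1OC
F3 | step 6 | [4-(benzyloxy)-3,5-dimethoxyphenyl]magnesium bromide | COc1cc([Mg]Br)cc(OC)c1OCc1ccccc1
F4 | step 6 | (2R,3R,4S,5S)-2-[4-(benzyloxy)-3,5-dimethoxyphenyl]-5-(3,4-dimethoxyphenyl)-3,4-dimethyloxolane | COc1ccc([C@H]2O[C@@H](c3cc(OC)c(OCc4ccccc4)c(OC)c3)[C@H](C)[C@@H]2C)cc1OC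
F5 | step 3 | (3R,4S,5S)-5-(3,4-dimethoxyphenyl)-2-methoxy-3,4-dimethyloxolane, anomeric mixture | COc1ccc([C@H]2OC(OC)[C@H](C)[C@@H]2C)cc1OC
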